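**Retrosynthetic overview**
- Key disconnection: the diaryl ether C–O bond between ring A (the 3,5-dibromo-2-hydroxyphenyl ring) and the bromine-flanked oxygen of ring B (the tribromophenol ring). Both rings are bought as benzenes; no ring is built.
- Ring A comes from 2-amino-4,6-dibromophenol 1 and ring B from 3,5-dibromosalicylaldehyde 2. Amine 1 is turned into ortho-quinone diazide 3, whose carbene inserts into the O–H of 2 to give diaryl ether 4.
- The formyl group of ring B is a masked hydroxyl (Baeyer–Villiger through formate 5 to diol 6), so only the intended ring B oxygen can be arylated.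
- The fifth bromine goes in last, ortho to the unmasked ring B hydroxyl, to give 7.

Assumption: the target has no stereocentre and its diaryl ether axis rotates freely, so it is achiral and the route simply delivers the one compound drawn. Rh2(esp)2 is dirhodium bis(α,α,α′,α′-tetramethyl-1,3-benzenedipropanoate).

**Step 1**
Reactants: 1 2-amino-4,6-dibromophenol
Product: 3 2,4-dibromo-6-diazocyclohexa-2,4-dien-1-one
Conditions: t-BuONO (1.2 equiv), AcOH (cat.), MeCN, 0 °C, dark
Reagents that add atoms: tert-butyl nitrite, CC(C)(C)ON=O
Why: Aprotic diazotization of an ortho-aminophenol: nitrosation of the amine by the alkyl nitrite and loss of water give the diazonium phenolate, which is the neutral, isolable ortho-quinone diazide, with both bromines untouched and no stereocentre formed.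

**Step 2**
Reactants: 3 2,4-dibromo-6-diazocyclohexa-2,4-dien-1-one; 2 3,5-dibromo-2-hydroxybenzaldehyde (3,5-dibromosalicylaldehyde)
Product: 4 3,5-dibromo-2-(3,5-dibromo-2-hydroxyphenoxy)benzaldehyde
Conditions: Rh2(esp)2 (2 mol%), 2 (3 equiv), 4 Å MS, ClCH2CH2Cl, 60 °C, slow addition of 3 (4 h), dark
Reagents that add atoms: none
Why: Proposed new method: loss of N2 from 3 on the dirhodium catalyst gives a catalyst-bound quinoid carbene (an ortho-oxidoaryl cation equivalent; metal binding suppresses the Wolff ring contraction of the free ketocarbene), the phenolic oxygen of 2 attacks the carbene carbon to give an oxonium ylide, and proton transfer to the ring A oxygen with rearomatisation releases 4 with the new aryl C–O bond exactly at the former diazo carbon, while the formyl group keeps the second ring B oxygen masked and excess 2 with slow addition of 3 limits carbene dimerisation and insertion into the product hydroxyl; the closest known reaction types are dirhodium-catalysed O–H insertion of α-diazocarbonyl compounds into phenols (where an ortho carbonyl is tolerated and the O–H reacts first) and metal-catalysed arylations with para-quinone diazides, whereas O–H insertion of an ortho-quinone diazide into a hindered, electron-poor phenol to make a 2-hydroxydiaryl ether has not been shown; no stereocentre is formed.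

**Step 3**
Reactants: 4 3,5-dibromo-2-(3,5-dibromo-2-hydroxyphenoxy)benzaldehyde
Product: 6 3,5-dibromo-2-(3,5-dibromo-2-hydroxyphenoxy)phenol, via aryl formate 5 (not isolated)
Conditions: mCPBA (2.5 equiv), CH2Cl2, 0 °C to rt; then MeOH, HCl (cat.), rt
Reagents that add atoms: mCPBA (3-chloroperoxybenzoic acid), OOC(=O)c1cccc(Cl)c1
Why: Baeyer–Villiger (Dakin-type) oxidation: in the Criegee adduct the aryl group, helped by its ortho aryloxy donor, migrates to oxygen to give formate 5, and acid-catalysed transesterification with methanol frees the phenol; no stereocentre is formed.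

**Step 4**
Reactants: 6 3,5-dibromo-2-(3,5-dibromo-2-hydroxyphenoxy)phenol
Product: 7 2,3,5-tribromo-6-(3,5-dibromo-2-hydroxyphenoxy)phenol
Conditions: NBS (1.05 equiv), iPr2NH (0.2 equiv), CH2Cl2, 0 °C
Reagents that add atoms: N-bromosuccinimide (NBS), O=C1CCC(=O)N1Br
Why: Amine-mediated ortho-selective electrophilic aromatic bromination: the N-bromoamine formed from NBS and iPr2NH is hydrogen-bonded to the ring B hydroxyl and delivers bromine to its only free ortho position, while the para position is shielded between two bromines and ring A has no free position ortho or para to its hydroxyl; no stereocentre is formed.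

**Compound list** (no compound carries a stereo element)
1 | 2-amino-4,6-dibromophenol | Nc1cc(Br)cc(Br)c1O | starting material
2 | 3,5-dibromo-2-hydroxybenzaldehyde (3,5-dibromosalicylaldehyde) | O=Cc1cc(Br)cc(Br)c1O | starting material
3 | 2,4-dibromo-6-diazocyclohexa-2,4-dien-1-one | O=C1C(Br)=CC(Br)=CC1=[N+]=[N-] | intermediate
4 | 3,5-dibromo-2-(3,5-dibromo-2-hydroxyphenoxy)benzaldehyde | O=Cc1cc(Br)cc(Br)c1Oc1cc(Br)cc(Br)c1O | intermediate
5 | 3,5-dibromo-2-(3,5-dibromo-2-hydroxyphenoxy)phenyl formate | O=COc1cc(Br)cc(Br)c1Oc1cc(Br)cc(Br)c1O | intermediate (not isolated)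
6 | 3,5-dibromo-2-(3,5-dibromo-2-hydroxyphenoxy)phenol | Oc1cc(Br)cc(Br)c1Oc1cc(Br)cc(Br)c1O | intermediate
7 | 2,3,5-tribromo-6-(3,5-dibromo-2-hydroxyphenoxy)phenol | Oc1c(Br)cc(Br)cc1Oc1c(Br)cc(Br)c(Br)c1O | target

**Totals**
Total step count: 4. Longest linear sequence: 4 steps (1 → 3 → 4 → 6 → 7). Diazo oxide 3 is potentially shock- and light-sensitive: make it on gram scale or less, keep it cold and dark, and use it promptly.

**Three steps most likely to fail**

Step 2 (the proposed new O–H insertion). It may lose out to Wolff ring contraction, carbene dimerisation or attack at the formyl oxygen. The fallback makes the ether bond by classical nucleophilic aromatic substitution and sets out from 2. With K2CO3 in DMF at 110 °C, 2 displaces the fluoride of bought 2,4-dibromo-6-fluorobenzaldehyde F1; fluoride ortho to the formyl group leaves far faster than either bromide. This gives 3,5-dibromo-2-(3,5-dibromo-2-formylphenoxy)benzaldehyde F2. Double Baeyer–Villiger oxidation with mCPBA in CH2Cl2 gives 3,5-dibromo-2-[3,5-dibromo-2-(formyloxy)phenoxy]phenyl formate F3, which is not isolated, and methanolysis with catalytic HCl comes back to the route at 6.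

Step 3 (Baeyer–Villiger on an electron-poor ring). Hydride migration could give the benzoic acid instead of the formate. The fallback carries the second ring B oxygen as a methyl ether instead of a formyl group and sets out from 3. Under the conditions of step 2, the carbene from 3 inserts into the O–H of bought 2,4-dibromo-6-methoxyphenol F4 to give 2,4-dibromo-6-(2,4-dibromo-6-methoxyphenoxy)phenol F5. BBr3 in CH2Cl2 (−78 °C to rt) then cleaves the methyl ether and comes back to the route at 6.

Step 4 (regioselective last bromination). Bromination para to the ring B hydroxyl, or over-bromination, would give isomers that are hard to separate. The fallback builds the fifth bromine into the ring B partner before the coupling, where its position is unambiguous, and sets out from 3. Bought 2-bromo-6-hydroxybenzaldehyde F6 is dibrominated ortho and para to its hydroxyl (Br2, NaOAc, AcOH, rt) to give 3,5,6-tribromo-2-hydroxybenzaldehyde F7. The carbene from 3 is inserted into its O–H as in step 2 to give 2,3,5-tribromo-6-(3,5-dibromo-2-hydroxyphenoxy)benzaldehyde F8. Baeyer–Villiger oxidation and methanolysis as in step 3, through 2,3,5-tribromo-6-(3,5-dibromo-2-hydroxyphenoxy)phenyl formate F9 (not isolated), come back to the route at 7.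

**Further compounds**
F1 | step 2 | 2,4-dibromo-6-fluorobenzaldehyde | O=Cc1c(F)cc(Br)cc1Br
F2 | step 2 | 3,5-dibromo-2-(3,5-dibromo-2-formylphenoxy)benzaldehyde | O=Cc1cc(Br)cc(Br)c1Oc1cc(Br)cc(Br)c1C=O
F3 | step 2 | 3,5-dibromo-2-[3,5-dibromo-2-(formyloxy)phenoxy]phenyl formate | O=COc1cc(Br)cc(Br)c1Oc1cc(Br)cc(Br)c1OC=O
F4 | step 3 | 2,4-dibromo-6-methoxyphenol | COc1cc(Br)cc(Br)c1O
F5 | step 3 | 2,4-dibromo-6-(2,4-dibromo-6-methoxyphenoxy)phenol | COc1cc(Br)cc(Br)c1Oc1cc(Br)cc(Br)c1O
F6 | step 4 | 2-bromo-6-hydroxybenzaldehyde | O=Cc1c(O)cccc1Br
F7 | step 4 | 3,5,6-tribromo-2-hydroxybenzaldehyde | O=Cc1c(O)c(Br)cc(Br)c1Br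
F8 | step 4 | 2,3,5-tribromo-6-(3,5-dibromo-2-hydroxyphenoxy)benzaldehyde | O=Cc1c(Br)c(Br)cc(Br)c1Oc1cc(Br)cc(Br)c1O
F9 | step 4 | 2,3,5-tribromo-6-(3,5-dibromo-2-hydroxyphenoxy)phenyl formate | O=COc1c(Br)c(Br)cc(Br)c1Oc1cc(Br)cc(Br)c1O
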